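**Retrosynthetic overview**
- The target is reached from its 3-O-benzyl-5-O-methyl ether by one Lewis-acid step that cleaves only the two ethers chelated to the C4 carbonyl (3-OBn and peri 5-OMe).
- The strategy rests on C8a of ring A: it is the only hydrogen-bearing carbon of the tetra-oxygenated benzene ring and lies para to the C6 methoxy and ortho to the C8 methoxy group. The O1–C8a bond is therefore made by anodic C–H/O–H coupling of an open 2-benzyloxy-1,3-diaryl-1,3-diketone, which closes the pyran-4-one ring C.
- The diketone is cut at C3–C4 into 2,3,4,5-tetramethoxybenzoyl chloride and 2-(benzyloxy)-1-(4-methoxyphenyl)ethanone.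
- The acid chloride comes from 3,4,5-trimethoxybenzoic acid (ortho-bromination, Cu-catalysed methoxylation). The ketone comes from benzyloxyacetyl chloride through its Weinreb amide and 4-methoxyphenylmagnesium bromide.
- Ring order: rings A and B are bought; ring C is the only ring formed (step 7).

Key step: step 7

Remark: the target has no stereocentre, so no enantiocontrol is needed; diketone 9 is racemic at its single sp3 centre, which becomes sp2 in step 7.

**Step 1**
Reactants: 1 3,4,5-trimethoxybenzoic acid
Product: 2 2-bromo-3,4,5-trimethoxybenzoic acid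
Conditions: Br2 (1.1 equiv), CHCl3, reflux
Reagents that add atoms: bromine, BrBr
Why: Electrophilic aromatic bromination; the two equivalent free positions are ortho/para to methoxy groups, and the first bromine deactivates and shields the ring against a second one.

**Step 2**
Reactants: 2 2-bromo-3,4,5-trimethoxybenzoic acid
Product: 3 2,3,4,5-tetramethoxybenzoic acid
Conditions: NaOMe (6 equiv), CuBr (0.2 equiv), MeOH–DMF, 110 °C; then 2 M HCl
Reagents that add atoms: sodium methoxide, C[O-].[Na+]
Why: Ullmann-type copper-catalysed methoxylation of an aryl bromide, accelerated by the ortho-carboxylate (the effect used in Hurtley-type couplings of 2-bromobenzoic acids).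

**Step 3**
Reactants: 3 2,3,4,5-tetramethoxybenzoic acid
Product: 4 2,3,4,5-tetramethoxybenzoyl chloride
Conditions: (COCl)2 (1.3 equiv), DMF (cat.), CH2Cl2, 0 °C to rt; evaporate, use crude
Reagents that add atoms: oxalyl chloride, O=C(Cl)C(=O)Cl
Why: Standard acid chloride formation through the Vilsmeier-type chloroiminium catalyst; aryl methyl ethers are inert to it.

**Step 4**
Reactants: 5 benzyloxyacetyl chloride
Product: 6 2-(benzyloxy)-N-methoxy-N-methylacetamide
Conditions: MeNH(OMe)·HCl (1.1 equiv), Et3N (2.2 equiv), CH2Cl2, 0 °C to rt
Reagents that add atoms: N,O-dimethylhydroxylamine hydrochloride, CNOC.Cl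
Why: Simple N-acylation of the hydroxylamine gives the Weinreb amide.

**Step 5**
Reactants: 6 2-(benzyloxy)-N-methoxy-N-methylacetamide; 7 4-methoxyphenylmagnesium bromide (THF solution)
Product: 8 2-(benzyloxy)-1-(4-methoxyphenyl)ethan-1-one
Conditions: THF, 0 °C; then 1 M HCl
Reagents that add atoms: none
Why: Weinreb ketone synthesis; the chelated tetrahedral magnesium adduct survives until work-up, so no over-addition occurs, and the route avoids displacing a phenacyl bromide with an alkoxide.

**Step 6**
Reactants: 8 2-(benzyloxy)-1-(4-methoxyphenyl)ethan-1-one; 4 2,3,4,5-tetramethoxybenzoyl chloride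
Product: 9 (±)-2-(benzyloxy)-1-(4-methoxyphenyl)-3-(2,3,4,5-tetramethoxyphenyl)propane-1,3-dione
Conditions: MgBr2·OEt2 (2.5 equiv), i-Pr2NEt (3 equiv), CH2Cl2, 0 °C to rt; then cold 1 M HCl
Reagents that add atoms: none
Why: Soft-enolisation C-acylation (Claisen-type); magnesium chelation of the carbonyl and the α-benzyloxy oxygen acidifies the CH2, and the magnesium enolate is acylated on carbon, the product being held as its magnesium diketonate until work-up.

**Step 7**
Reactants: 9 (±)-2-(benzyloxy)-1-(4-methoxyphenyl)-3-(2,3,4,5-tetramethoxyphenyl)propane-1,3-dione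
Product: 10 3-(benzyloxy)-5,6,7,8-tetramethoxy-2-(4-methoxyphenyl)-4H-chromen-4-one
Conditions: graphite anode, Pt cathode, undivided cell, constant current (ca. 5 mA cm−2, 2.2 F mol−1), n-Bu4NPF6 (0.1 M), anhydrous HFIP–CH2Cl2 (4:1), no base, rt
Reagents that add atoms: none
Why: Proposed new method: the tetramethoxybenzoyl ring is the most electron-rich π-system of 9 and should be oxidised first to its radical cation, whose positive charge is largest at C6' (para to the C3' and ortho to the C5' methoxy group); the oxygen of the anisoyl carbonyl (or of its enol) attacks this carbon, and loss of a second electron and of two protons (C6'–H and the C2/enol H) gives the aromatic chromone while the cathode turns the protons into H2. The closest known reaction types are anodic dehydrogenative C–H/O–H lactonisation of 2-arylbenzoic acids and iodine(III)-mediated oxidative C–O cyclisations of methoxyarenes in fluorinated alcohols, whereas this O1–C8a bond is normally made by O-arylation of a 2-haloaryl diketone. Ring C (O1, C2, C3, C4, C4a, C8a) is closed by the O1–C8a bond in a 6-endo attack of oxygen on the arene carbon through a six-membered transition state. No stereocentre is formed, and the racemic C2 centre of 9 becomes the sp2 C3 of the chromone. The step needs site selectivity for C6'–H over ipso attack at the C2' methoxy carbon and oxidation of the correct ring: the ipso adduct has no proton to lose and can reopen while the C–H adduct rearomatises irreversibly, the anisoyl ring is harder to oxidise and its ortho C–H is meta to its methoxy group, and the benzyl ether oxidises only at much higher potential. HFIP should stabilise the radical cation, omitting base keeps the diketone neutral so that the arene and not an enolate is oxidised, and ring A of 10 has no C–H left, so under anhydrous conditions its radical cation has no substitution channel.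

**Step 8**
Reactants: 10 3-(benzyloxy)-5,6,7,8-tetramethoxy-2-(4-methoxyphenyl)-4H-chromen-4-one
Product: 11 3,5-dihydroxy-6,7,8-trimethoxy-2-(4-methoxyphenyl)-4H-chromen-4-one (3,5-dihydroxy-6,7,8,4'-tetramethoxyflavone)
Conditions: BCl3 (4 equiv), pentamethylbenzene (3 equiv), CH2Cl2, −78 °C to rt; then MeOH, aq. NaHCO3
Reagents that add atoms: none
Why: Chelation-controlled Lewis-acid ether cleavage; BCl3 bound to the C4 carbonyl cleaves only the two ethers whose oxygens chelate it (3-O-benzyl and peri 5-O-methyl), pentamethylbenzene traps the benzyl cation, and the non-chelated 6-, 7-, 8- and 4'-methyl ethers should remain.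

**Compound list**
1 | 3,4,5-trimethoxybenzoic acid | COc1cc(cc(OC)c1OC)C(=O)O | starting material
2 | 2-bromo-3,4,5-trimethoxybenzoic acid | COc1cc(C(=O)O)c(Br)c(OC)c1OC | intermediate
3 | 2,3,4,5-tetramethoxybenzoic acid | COc1cc(C(=O)O)c(OC)c(OC)c1OC | intermediate
4 | 2,3,4,5-tetramethoxybenzoyl chloride | COc1cc(C(=O)Cl)c(OC)c(OC)c1OC | intermediate
5 | benzyloxyacetyl chloride | O=C(Cl)COCc1ccccc1 | starting material
6 | 2-(benzyloxy)-N-methoxy-N-methylacetamide | CON(C)C(=O)COCc1ccccc1 | intermediate
7 | 4-methoxyphenylmagnesium bromide | COc1ccc([Mg]Br)cc1 | starting material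
8 | 2-(benzyloxy)-1-(4-methoxyphenyl)ethan-1-one | COc1ccc(cc1)C(=O)COCc1ccccc1 | intermediate
9 | (±)-2-(benzyloxy)-1-(4-methoxyphenyl)-3-(2,3,4,5-tetramethoxyphenyl)propane-1,3-dione | COc1ccc(cc1)C(=O)C(OCc1ccccc1)C(=O)c1cc(OC)c(OC)c(OC)c1OC | intermediate
10 | 3-(benzyloxy)-5,6,7,8-tetramethoxy-2-(4-methoxyphenyl)-4H-chromen-4-one | COc1ccc(cc1)-c1oc2c(OC)c(OC)c(OC)c(OC)c2c(=O)c1OCc1ccccc1 | intermediate
11 | 3,5-dihydroxy-6,7,8-trimethoxy-2-(4-methoxyphenyl)-4H-chromen-4-one | COc1ccc(-c2oc3c(OC)c(OC)c(OC)c(O)c3c(=O)c2O)cc1 | target

**Step count**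
Total steps: 8. Longest linear sequence: 6 (steps 1, 2, 3, 6, 7, 8).

**Steps most likely to fail**

1. Step 7 (proposed new method). Electron transfer may take place at the enol or diketone and not at ring A, leading to radical dimerisation. The oxygen may add ipso at the methoxy-bearing C2' and go on to loss of methanol or to quinone-ketal formation. The product may be over-oxidised or anodically demethylated, or the electrode may passivate. Fallback by known chemistry, setting out from 3 and 8 and coming back at 10: acid 3 is brominated at its only free ring position (Br2, AcOH, rt) to 2-bromo-3,4,5,6-tetramethoxybenzoic acid F1. This is converted with (COCl)2/DMF into 2-bromo-3,4,5,6-tetramethoxybenzoyl chloride F2, which acylates ketone 8 under the soft-enolisation conditions of step 6 to give 2-(benzyloxy)-1-(2-bromo-3,4,5,6-tetramethoxyphenyl)-3-(4-methoxyphenyl)propane-1,3-dione F3. Copper-catalysed intramolecular Ullmann O-arylation of the enolate (CuI, 1,10-phenanthroline, K2CO3, DMF, 100 °C) then forms the same O1–C8a bond and should give 10.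

2. Step 6. The enolate may be acylated on oxygen or twice, the electron-rich ortho-substituted acid chloride may react sluggishly, and the diketone may undergo retro-Claisen cleavage during work-up. Fallback, setting out from 4 and 8 and coming back at 9: acid chloride 4 is reduced with LiAlH(Ot-Bu)3 (THF, −78 °C) to 2,3,4,5-tetramethoxybenzaldehyde F4. The lithium enolate of 8 (LDA, THF, −78 °C) is added to F4 to give the aldol 2-(benzyloxy)-3-hydroxy-1-(4-methoxyphenyl)-3-(2,3,4,5-tetramethoxyphenyl)propan-1-one F5, as a diastereomer mixture of no consequence. Dess–Martin oxidation (NaHCO3, CH2Cl2) should then give 9.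

3. Step 8. A second methyl ether (at C6) may be cleaved once the boron chelate at O5 has formed, ring B may be benzylated if cation trapping is incomplete, or debenzylation may stop short. Fallback, setting out from 10 and coming back at 11: hydrogenolysis (H2, Pd/C, EtOAc) removes only the benzyl group to give 3-hydroxy-5,6,7,8-tetramethoxy-2-(4-methoxyphenyl)-4H-chromen-4-one F6. Selective peri demethylation with AlCl3 in MeCN at rt, through the C4=O/C5–O aluminium chelate, followed by dilute HCl should give 11.

**Further compounds**
F1 | step 7 | 2-bromo-3,4,5,6-tetramethoxybenzoic acid | COc1c(Br)c(C(=O)O)c(OC)c(OC)c1OC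
F2 | step 7 | 2-bromo-3,4,5,6-tetramethoxybenzoyl chloride | COc1c(Br)c(C(=O)Cl)c(OC)c(OC)c1OC
F3 | step 7 | 2-(benzyloxy)-1-(2-bromo-3,4,5,6-tetramethoxyphenyl)-3-(4-methoxyphenyl)propane-1,3-dione | COc1ccc(cc1)C(=O)C(OCc1ccccc1)C(=O)c1c(Br)c(OC)c(OC)c(OC)c1OC
F4 | step 6 | 2,3,4,5-tetramethoxybenzaldehyde | COc1cc(C=O)c(OC)c(OC)c1OC
F5 | step 6 | 2-(benzyloxy)-3-hydroxy-1-(4-methoxyphenyl)-3-(2,3,4,5-tetramethoxyphenyl)propan-1-one (diastereomer mixture, racemic) | COc1ccc(cc1)C(=O)C(OCc1ccccc1)C(O)c1cc(OC)c(OC)c(OC)c1OC
F6 | step 8 | 3-hydroxy-5,6,7,8-tetramethoxy-2-(4-methoxyphenyl)-4H-chromen-4-one | COc1ccc(cc1)-c1oc2c(OC)c(OC)c(OC)c(OC)c2c(=O)c1O
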